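**Retrosynthetic overview**

1. Target ⇐ desilylation and C8 acylation of a macrocyclic C8 alcohol. The ten-membered ring is closed last through the C7–C8 bond, by a light-driven chromium-catalysed Barbier allylation of an α-acetoxy aldehyde with a tethered 3-(bromomethyl)butenolide; this also sets C7 and C8 and unveils the α-methylene lactone.
2. The butenolide (first ring) ⇐ ring-closing metathesis of a 2-(bromomethyl)acrylate on the C6 carbinol; the aldehyde ⇐ the C8/C9 diol (acetonide).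
3. The open C1–C10 chain ⇐ B-alkyl Suzuki coupling (C3–C4) of a West (Z)-vinyl bromide with an East diene.
4. West ⇐ (S)-but-3-ene-1,2-diol (C6) by bromo-Wittig olefination; East ⇐ the malic-acid-derived methyl dioxolanylacetate (C9) and acrolein by aldol/elimination; C2' ⇐ (S)-2-methylbutanoic anhydride.
5. Ring order: five-membered lactone first, ten-membered carbocycle second.

Assumption: the SMILES is read as the (3aS,4R,5S,6Z,10E,11aR) lactone carrying an (S)-2-methylbutanoate; germacrane numbering is used below (C6 lactone carbinol, C7 ring fusion, C8 and C9 ester carbons, C1=C10 and C4=C5 alkenes, C14 and C15 hydroxymethyls, C11–C13 lactone carbons, C2' the side-chain stereocentre).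

**Step 1**
Reactants: 1 (2S)-but-3-ene-1,2-diol
Product: 2 (3S)-3,4-bis[(triethylsilyl)oxy]but-1-ene
Conditions: TESCl (2.3 equiv), imidazole, CH2Cl2, 0 °C to rt
Reagents that add atoms: chlorotriethylsilane CC[Si](Cl)(CC)CC
Why: Double silyl ether formation masks both hydroxyls so the primary one can be oxidised selectively next, and the C6 stereocentre bought with 1 is not touched.

**Step 2**
Reactants: 2 (3S)-3,4-bis[(triethylsilyl)oxy]but-1-ene
Product: 3 (2S)-2-[(triethylsilyl)oxy]but-3-enal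
Conditions: (COCl)2, DMSO, CH2Cl2, −78 to −40 °C; then Et3N, −78 to 0 °C; used crude
Reagents that add atoms: none
Why: Under Swern oxidation conditions a primary triethylsilyl ether is cleaved and oxidised directly to the aldehyde while the secondary one is inert, so the α-silyloxy aldehyde forms cold and is used at once without erosion at C6.

**Step 3**
Reactants: 3 (2S)-2-[(triethylsilyl)oxy]but-3-enal; 4 ethyl (triphenylphosphoranylidene)acetate
Product: 6 ethyl (2Z,4S)-2-bromo-4-[(triethylsilyl)oxy]hexa-2,5-dienoate, via bromo ylide 5 (not isolated)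
Conditions: 4, NBS, CH2Cl2, −20 °C; then 3, −20 °C to rt
Reagents that add atoms: N-bromosuccinimide O=C1CCC(=O)N1Br
Why: Wittig olefination with the α-bromo stabilised ylide places the aldehyde carbon trans to the ester and so cis to bromine (Z-bromoalkene), which fixes the later C4=C5 geometry and leaves C6 alone.

**Step 4**
Reactants: 6 ethyl (2Z,4S)-2-bromo-4-[(triethylsilyl)oxy]hexa-2,5-dienoate
Product: 8 (2Z,4S)-2-bromohexa-2,5-diene-1,4-diol, via mono-silyl alcohol 7 (not isolated)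
Conditions: i-Bu2AlH, CH2Cl2, −78 °C; then 1 M HCl, THF, 0 °C
Reagents that add atoms: none
Why: i-Bu2AlH reduces the enoate 1,2 to the allylic alcohol without touching the vinyl bromide, and the dilute acid work-up hydrolyses the secondary triethylsilyl ether (ester reduction, acidic desilylation).

**Step 5**
Reactants: 8 (2Z,4S)-2-bromohexa-2,5-diene-1,4-diol
Product: 9 (3S,4Z)-5-bromo-6-[(tert-butyldiphenylsilyl)oxy]hexa-1,4-dien-3-ol
Conditions: TBDPSCl (1.05 equiv), imidazole, CH2Cl2, −20 to 0 °C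
Reagents that add atoms: tert-butyl(chloro)diphenylsilane CC(C)(C)[Si](Cl)(c1ccccc1)c1ccccc1
Why: Selective silyl ether formation, because the primary allylic hydroxyl (C15) reacts far faster with the bulky silyl chloride than the hindered secondary C6 hydroxyl.

**Step 6**
Reactants: 10 methyl [(4S)-2,2-dimethyl-1,3-dioxolan-4-yl]acetate; 11 acrolein
Product: 14 methyl (2E)-2-[(4S)-2,2-dimethyl-1,3-dioxolan-4-yl]penta-2,4-dienoate, via aldol adduct 12 (not isolated), via allylic mesylate 13 (not isolated)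
Conditions: LiN(i-Pr)2, THF, −78 °C; acrolein; MsCl, −78 to 0 °C; DBU, 0 °C to rt
Reagents that add atoms: none
Why: Aldol addition of the lithium enolate (stable to β-elimination at −78 °C) to acrolein, mesylation and E1cB elimination give the conjugated dienoate with the vinyl group trans to the ester (the favoured E isomer, needed for C1=C10), and the bought C9 centre is not involved.

**Step 7**
Reactants: 14 methyl (2E)-2-[(4S)-2,2-dimethyl-1,3-dioxolan-4-yl]penta-2,4-dienoate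
Product: 15 (2Z)-2-[(4S)-2,2-dimethyl-1,3-dioxolan-4-yl]penta-2,4-dien-1-ol
Conditions: i-Bu2AlH, CH2Cl2, −78 °C
Reagents that add atoms: none
Why: 1,2-Reduction of the conjugated ester by i-Bu2AlH gives the dienol (C14–OH) with the alkene geometry and C9 unchanged.

**Step 8**
Reactants: 15 (2Z)-2-[(4S)-2,2-dimethyl-1,3-dioxolan-4-yl]penta-2,4-dien-1-ol
Product: 16 tert-butyl({(2Z)-2-[(4S)-2,2-dimethyl-1,3-dioxolan-4-yl]penta-2,4-dien-1-yl}oxy)diphenylsilane
Conditions: TBDPSCl, imidazole, CH2Cl2, 0 °C to rt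
Reagents that add atoms: tert-butyl(chloro)diphenylsilane CC(C)(C)[Si](Cl)(c1ccccc1)c1ccccc1
Why: Silyl ether formation protects C14–OH with an acid-stable group for the rest of the route.

**Step 9**
Reactants: 16 tert-butyl({(2Z)-2-[(4S)-2,2-dimethyl-1,3-dioxolan-4-yl]penta-2,4-dien-1-yl}oxy)diphenylsilane; 9 (3S,4Z)-5-bromo-6-[(tert-butyldiphenylsilyl)oxy]hexa-1,4-dien-3-ol
Product: 18 (3S,4E,8Z)-10-[(tert-butyldiphenylsilyl)oxy]-5-{[(tert-butyldiphenylsilyl)oxy]methyl}-9-[(4S)-2,2-dimethyl-1,3-dioxolan-4-yl]deca-1,4,8-trien-3-ol, via alkylborane 17 (not isolated)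
Conditions: 9-BBN-H (1.05 equiv), THF, 0 °C to rt; then 9, Pd(dppf)Cl2 (5 mol %), AsPh3, Cs2CO3, DMF/H2O, rt
Reagents that add atoms: none
Why: Anti-Markovnikov hydroboration of the only monosubstituted alkene of 16, then B-alkyl Suzuki–Miyaura coupling with the vinyl bromide with retention, forms C3–C4 and the C4=C5 alkene with C3 cis to C6; the free C6 hydroxyl is tolerated.

**Step 10**
Reactants: 18 (3S,4E,8Z)-10-[(tert-butyldiphenylsilyl)oxy]-5-{[(tert-butyldiphenylsilyl)oxy]methyl}-9-[(4S)-2,2-dimethyl-1,3-dioxolan-4-yl]deca-1,4,8-trien-3-ol; 19 2-(bromomethyl)prop-2-enoic acid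
Product: 21 (3S,4E,8Z)-10-[(tert-butyldiphenylsilyl)oxy]-5-{[(tert-butyldiphenylsilyl)oxy]methyl}-9-[(4S)-2,2-dimethyl-1,3-dioxolan-4-yl]deca-1,4,8-trien-3-yl 2-(bromomethyl)prop-2-enoate, via acid chloride 20 (not isolated)
Conditions: 19, (COCl)2, cat. DMF, CH2Cl2, 0 °C to rt; then 18, 2,6-di-tert-butyl-4-methylpyridine, CH2Cl2, −20 °C to rt
Reagents that add atoms: none
Why: O-Acylation of the C6 alcohol by the acid chloride with a hindered, non-nucleophilic pyridine base that cannot displace the allylic bromide; the C6–O bond is not broken, so configuration is retained.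

**Step 11**
Reactants: 21 (3S,4E,8Z)-10-[(tert-butyldiphenylsilyl)oxy]-5-{[(tert-butyldiphenylsilyl)oxy]methyl}-9-[(4S)-2,2-dimethyl-1,3-dioxolan-4-yl]deca-1,4,8-trien-3-yl 2-(bromomethyl)prop-2-enoate
Product: 22 (5R)-3-(bromomethyl)-5-[(1E,5Z)-7-[(tert-butyldiphenylsilyl)oxy]-2-{[(tert-butyldiphenylsilyl)oxy]methyl}-6-[(4S)-2,2-dimethyl-1,3-dioxolan-4-yl]hepta-1,5-dien-1-yl]furan-2(5H)-one
Conditions: second-generation Grubbs catalyst (10 mol %), toluene (5 mM), 80 °C
Reagents that add atoms: none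
Why: Ring-closing metathesis between the terminal vinyl group and the acrylate closes the butenolide (C7=C11) with loss of ethylene, the two trisubstituted alkenes being inert to the ruthenium carbene.

**Step 12**
Reactants: 22 (5R)-3-(bromomethyl)-5-[(1E,5Z)-7-[(tert-butyldiphenylsilyl)oxy]-2-{[(tert-butyldiphenylsilyl)oxy]methyl}-6-[(4S)-2,2-dimethyl-1,3-dioxolan-4-yl]hepta-1,5-dien-1-yl]furan-2(5H)-one
Product: 23 (5R)-3-(bromomethyl)-5-[(1E,5Z,7S)-2,6-bis{[(tert-butyldiphenylsilyl)oxy]methyl}-7,8-dihydroxyocta-1,5-dien-1-yl]furan-2(5H)-one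
Conditions: AcOH/H2O (4:1), 40 °C
Reagents that add atoms: none
Why: Acid-catalysed acetal hydrolysis frees the C8/C9 diol while the TBDPS ethers, the allylic bromide and the butenolide survive aqueous acetic acid.

**Step 13**
Reactants: 23 (5R)-3-(bromomethyl)-5-[(1E,5Z,7S)-2,6-bis{[(tert-butyldiphenylsilyl)oxy]methyl}-7,8-dihydroxyocta-1,5-dien-1-yl]furan-2(5H)-one
Product: 25 (2S,3Z,7E)-8-[(2R)-4-(bromomethyl)-5-oxo-2,5-dihydrofuran-2-yl]-3,7-bis{[(tert-butyldiphenylsilyl)oxy]methyl}-1-hydroxyocta-3,7-dien-2-yl acetate, via cyclic orthoacetate 24 (not isolated)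
Conditions: MeC(OMe)3, PPTS (cat.), CH2Cl2, rt; then AcOH/H2O, 0 °C; used directly
Reagents that add atoms: trimethyl orthoacetate COC(C)(OC)OC; water O
Why: Regioselective monoacylation through a cyclic orthoester, whose hydrolysis expels the less hindered primary oxygen and leaves the acetate on the secondary C9 oxygen, with no amine base that would attack the allylic bromide.

**Step 14**
Reactants: 25 (2S,3Z,7E)-8-[(2R)-4-(bromomethyl)-5-oxo-2,5-dihydrofuran-2-yl]-3,7-bis{[(tert-butyldiphenylsilyl)oxy]methyl}-1-hydroxyocta-3,7-dien-2-yl acetate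
Product: 26 (2S,3Z,7E)-8-[(2R)-4-(bromomethyl)-5-oxo-2,5-dihydrofuran-2-yl]-3,7-bis{[(tert-butyldiphenylsilyl)oxy]methyl}-1-oxoocta-3,7-dien-2-yl acetate
Conditions: TEMPO (10 mol %), PhI(OAc)2, CH2Cl2, rt
Reagents that add atoms: none
Why: Nitroxyl-catalysed oxidation of the primary alcohol stops at the aldehyde under neutral, non-nucleophilic conditions that preserve the α-acetoxy centre C9 and the allylic bromide.

**Step 15**
Reactants: 26 (2S,3Z,7E)-8-[(2R)-4-(bromomethyl)-5-oxo-2,5-dihydrofuran-2-yl]-3,7-bis{[(tert-butyldiphenylsilyl)oxy]methyl}-1-oxoocta-3,7-dien-2-yl acetate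
Product: 27 (3aR,4R,5S,6Z,10E,11aR)-6,10-bis{[(tert-butyldiphenylsilyl)oxy]methyl}-4-hydroxy-3-methylidene-2-oxo-2,3,3a,4,5,8,9,11a-octahydrocyclodeca[b]furan-5-yl acetate
Conditions: 4CzIPN (2 mol %), CrCl2 (15 mol %), Hantzsch ester (1.5 equiv), DMF/THF (2 mM), 450 nm LEDs, rt
Reagents that add atoms: none
Why: Proposed new method: a light-driven, chromium-catalysed intramolecular Barbier (Nozaki–Hiyama-type) allylation that closes the ten-membered ring; excited 4CzIPN is reduced by the Hantzsch ester and returns trivalent chromium to divalent chromium, which turns the allylic bromide into an allylchromium species bound at C13 that adds through C7 to the tethered aldehyde in a six-membered chair, and the Hantzsch pyridinium protonates the chromium alkoxide to close the cycle; C7 is attacked anti to the C6 side chain (trans-lactone), the ring-fixed allyl geometry with C9 equatorial gives the C7/C8 relationship of the target, and this is matched with Felkin–Anh control by the C9 acetate; the closest known reactions are stoichiometric CrCl2 Barbier macrocyclisations of 2-(bromomethyl)alkenoates onto aldehydes that form germacranolide rings, zinc or chromium Barbier reactions of 3-(bromomethyl)furan-2(5H)-ones with aldehydes, and intermolecular photoredox chromium allylations of aldehydes.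

**Step 16**
Reactants: 27 (3aR,4R,5S,6Z,10E,11aR)-6,10-bis{[(tert-butyldiphenylsilyl)oxy]methyl}-4-hydroxy-3-methylidene-2-oxo-2,3,3a,4,5,8,9,11a-octahydrocyclodeca[b]furan-5-yl acetate; 28 (2S)-2-methylbutanoic anhydride
Product: 29 (3aS,4R,5S,6Z,10E,11aR)-5-(acetyloxy)-6,10-bis{[(tert-butyldiphenylsilyl)oxy]methyl}-3-methylidene-2-oxo-2,3,3a,4,5,8,9,11a-octahydrocyclodeca[b]furan-4-yl (2S)-2-methylbutanoate
Conditions: 28, DMAP (cat.), Et3N, CH2Cl2, 0 °C
Reagents that add atoms: none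
Why: DMAP-catalysed acylation of the C8 hydroxyl with the enantiopure anhydride installs the (S)-2-methylbutanoate (C2' bought with 28) faster than any 1,2-acetyl shift and without epimerisation.

**Step 17**
Reactants: 29 (3aS,4R,5S,6Z,10E,11aR)-5-(acetyloxy)-6,10-bis{[(tert-butyldiphenylsilyl)oxy]methyl}-3-methylidene-2-oxo-2,3,3a,4,5,8,9,11a-octahydrocyclodeca[b]furan-4-yl (2S)-2-methylbutanoate
Product: 30 (3aS,4R,5S,6Z,10E,11aR)-5-(acetyloxy)-6,10-bis(hydroxymethyl)-3-methylidene-2-oxo-2,3,3a,4,5,8,9,11a-octahydrocyclodeca[b]furan-4-yl (2S)-2-methylbutanoate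
Conditions: HF·pyridine, pyridine, THF, 0 °C to rt
Reagents that add atoms: none
Why: Fluoride-mediated desilylation under buffered conditions removes both TBDPS ethers while the acetate, the 2-methylbutanoate and the α-methylene lactone are stable, giving the target.

**Compound list**

1 | (2S)-but-3-ene-1,2-diol | C=C[C@H](O)CO | starting material
2 | (3S)-3,4-bis[(triethylsilyl)oxy]but-1-ene | C=C[C@H](O[Si](CC)(CC)CC)CO[Si](CC)(CC)CC | intermediate
3 | (2S)-2-[(triethylsilyl)oxy]but-3-enal | C=C[C@H](O[Si](CC)(CC)CC)C=O | intermediate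
4 | ethyl (triphenylphosphoranylidene)acetate | CCOC(=O)C=P(c1ccccc1)(c1ccccc1)c1ccccc1 | starting material
5 | ethyl bromo(triphenylphosphoranylidene)acetate | CCOC(=O)C(Br)=P(c1ccccc1)(c1ccccc1)c1ccccc1 | intermediate
6 | ethyl (2Z,4S)-2-bromo-4-[(triethylsilyl)oxy]hexa-2,5-dienoate | CCOC(=O)/C(Br)=C/[C@@H](O[Si](CC)(CC)CC)C=C | intermediate
7 | (2Z,4S)-2-bromo-4-[(triethylsilyl)oxy]hexa-2,5-dien-1-ol | OC/C(Br)=C/[C@@H](O[Si](CC)(CC)CC)C=C | intermediate
8 | (2Z,4S)-2-bromohexa-2,5-diene-1,4-diol | OC/C(Br)=C/[C@@H](O)C=C | intermediate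
9 | (3S,4Z)-5-bromo-6-[(tert-butyldiphenylsilyl)oxy]hexa-1,4-dien-3-ol | CC(C)(C)[Si](OC/C(Br)=C/[C@@H](O)C=C)(c1ccccc1)c1ccccc1 | intermediate
10 | methyl [(4S)-2,2-dimethyl-1,3-dioxolan-4-yl]acetate | COC(=O)C[C@H]1COC(C)(C)O1 | starting material
11 | acrolein (prop-2-enal) | C=CC=O | starting material
12 | methyl 2-[(4S)-2,2-dimethyl-1,3-dioxolan-4-yl]-3-hydroxypent-4-enoate (lithium alkoxide in the flask, mixture at C2 and C3) | COC(=O)C(C(O)C=C)[C@H]1COC(C)(C)O1 | intermediate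
13 | methyl 2-[(4S)-2,2-dimethyl-1,3-dioxolan-4-yl]-3-[(methylsulfonyl)oxy]pent-4-enoate (mixture at C2 and C3) | COC(=O)C(C(OS(C)(=O)=O)C=C)[C@H]1COC(C)(C)O1 | intermediate
14 | methyl (2E)-2-[(4S)-2,2-dimethyl-1,3-dioxolan-4-yl]penta-2,4-dienoate | COC(=O)/C(=C/C=C)[C@H]1COC(C)(C)O1 | intermediate
15 | (2Z)-2-[(4S)-2,2-dimethyl-1,3-dioxolan-4-yl]penta-2,4-dien-1-ol | OC/C(=C/C=C)[C@H]1COC(C)(C)O1 | intermediate
16 | tert-butyl({(2Z)-2-[(4S)-2,2-dimethyl-1,3-dioxolan-4-yl]penta-2,4-dien-1-yl}oxy)diphenylsilane | CC(C)(C)[Si](OC/C(=C/C=C)[C@H]1COC(C)(C)O1)(c1ccccc1)c1ccccc1 | intermediate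
17 | 9-{(3Z)-5-[(tert-butyldiphenylsilyl)oxy]-4-[(4S)-2,2-dimethyl-1,3-dioxolan-4-yl]pent-3-en-1-yl}-9-borabicyclo[3.3.1]nonane | CC(C)(C)[Si](OC/C(=C/CCB1C2CCCC1CCC2)[C@H]1COC(C)(C)O1)(c1ccccc1)c1ccccc1 | intermediate
18 | (3S,4E,8Z)-10-[(tert-butyldiphenylsilyl)oxy]-5-{[(tert-butyldiphenylsilyl)oxy]methyl}-9-[(4S)-2,2-dimethyl-1,3-dioxolan-4-yl]deca-1,4,8-trien-3-ol | C=C[C@H](O)/C=C(/CO[Si](c1ccccc1)(c1ccccc1)C(C)(C)C)CC/C=C(/CO[Si](c1ccccc1)(c1ccccc1)C(C)(C)C)[C@H]1COC(C)(C)O1 | intermediate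
19 | 2-(bromomethyl)prop-2-enoic acid | C=C(CBr)C(=O)O | starting material
20 | 2-(bromomethyl)prop-2-enoyl chloride | C=C(CBr)C(Cl)=O | intermediate
21 | (3S,4E,8Z)-10-[(tert-butyldiphenylsilyl)oxy]-5-{[(tert-butyldiphenylsilyl)oxy]methyl}-9-[(4S)-2,2-dimethyl-1,3-dioxolan-4-yl]deca-1,4,8-trien-3-yl 2-(bromomethyl)prop-2-enoate | C=C[C@H](OC(=O)C(=C)CBr)/C=C(/CO[Si](c1ccccc1)(c1ccccc1)C(C)(C)C)CC/C=C(/CO[Si](c1ccccc1)(c1ccccc1)C(C)(C)C)[C@H]1COC(C)(C)O1 | intermediate
22 | (5R)-3-(bromomethyl)-5-[(1E,5Z)-7-[(tert-butyldiphenylsilyl)oxy]-2-{[(tert-butyldiphenylsilyl)oxy]methyl}-6-[(4S)-2,2-dimethyl-1,3-dioxolan-4-yl]hepta-1,5-dien-1-yl]furan-2(5H)-one | BrCC1=C[C@H](OC1=O)/C=C(/CO[Si](c2ccccc2)(c2ccccc2)C(C)(C)C)CC/C=C(/CO[Si](c2ccccc2)(c2ccccc2)C(C)(C)C)[C@H]1COC(C)(C)O1 | intermediate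
23 | (5R)-3-(bromomethyl)-5-[(1E,5Z,7S)-2,6-bis{[(tert-butyldiphenylsilyl)oxy]methyl}-7,8-dihydroxyocta-1,5-dien-1-yl]furan-2(5H)-one | BrCC1=C[C@H](OC1=O)/C=C(/CO[Si](c2ccccc2)(c2ccccc2)C(C)(C)C)CC/C=C(/CO[Si](c2ccccc2)(c2ccccc2)C(C)(C)C)[C@H](O)CO | intermediate
24 | (5R)-3-(bromomethyl)-5-[(1E,5Z)-7-[(tert-butyldiphenylsilyl)oxy]-2-{[(tert-butyldiphenylsilyl)oxy]methyl}-6-[(4S)-2-methoxy-2-methyl-1,3-dioxolan-4-yl]hepta-1,5-dien-1-yl]furan-2(5H)-one (both epimers at the orthoester carbon) | BrCC1=C[C@H](OC1=O)/C=C(/CO[Si](c2ccccc2)(c2ccccc2)C(C)(C)C)CC/C=C(/CO[Si](c2ccccc2)(c2ccccc2)C(C)(C)C)[C@H]1COC(C)(OC)O1 | intermediate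
25 | (2S,3Z,7E)-8-[(2R)-4-(bromomethyl)-5-oxo-2,5-dihydrofuran-2-yl]-3,7-bis{[(tert-butyldiphenylsilyl)oxy]methyl}-1-hydroxyocta-3,7-dien-2-yl acetate | BrCC1=C[C@H](OC1=O)/C=C(/CO[Si](c2ccccc2)(c2ccccc2)C(C)(C)C)CC/C=C(/CO[Si](c2ccccc2)(c2ccccc2)C(C)(C)C)[C@H](OC(C)=O)CO | intermediate
26 | (2S,3Z,7E)-8-[(2R)-4-(bromomethyl)-5-oxo-2,5-dihydrofuran-2-yl]-3,7-bis{[(tert-butyldiphenylsilyl)oxy]methyl}-1-oxoocta-3,7-dien-2-yl acetate | BrCC1=C[C@H](OC1=O)/C=C(/CO[Si](c2ccccc2)(c2ccccc2)C(C)(C)C)CC/C=C(/CO[Si](c2ccccc2)(c2ccccc2)C(C)(C)C)[C@H](OC(C)=O)C=O | intermediate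
27 | (3aR,4R,5S,6Z,10E,11aR)-6,10-bis{[(tert-butyldiphenylsilyl)oxy]methyl}-4-hydroxy-3-methylidene-2-oxo-2,3,3a,4,5,8,9,11a-octahydrocyclodeca[b]furan-5-yl acetate | C=C1C(=O)O[C@@H]2/C=C(/CO[Si](c3ccccc3)(c3ccccc3)C(C)(C)C)CC/C=C(/CO[Si](c3ccccc3)(c3ccccc3)C(C)(C)C)[C@H](OC(C)=O)[C@H](O)[C@@H]12 | intermediate
28 | (2S)-2-methylbutanoic anhydride | CC[C@H](C)C(=O)OC(=O)[C@@H](C)CC | starting material
29 | (3aS,4R,5S,6Z,10E,11aR)-5-(acetyloxy)-6,10-bis{[(tert-butyldiphenylsilyl)oxy]methyl}-3-methylidene-2-oxo-2,3,3a,4,5,8,9,11a-octahydrocyclodeca[b]furan-4-yl (2S)-2-methylbutanoate | C=C1C(=O)O[C@@H]2/C=C(/CO[Si](c3ccccc3)(c3ccccc3)C(C)(C)C)CC/C=C(/CO[Si](c3ccccc3)(c3ccccc3)C(C)(C)C)[C@H](OC(C)=O)[C@H](OC(=O)[C@@H](C)CC)[C@@H]12 | intermediate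
30 | (3aS,4R,5S,6Z,10E,11aR)-5-(acetyloxy)-6,10-bis(hydroxymethyl)-3-methylidene-2-oxo-2,3,3a,4,5,8,9,11a-octahydrocyclodeca[b]furan-4-yl (2S)-2-methylbutanoate | C=C1C(=O)O[C@@H]2/C=C(/CO)CC/C=C(/CO)[C@H](OC(C)=O)[C@H](OC(=O)[C@@H](C)CC)[C@@H]12 | target

**Step count**

Total: 17 steps. Longest linear sequence: 14 steps (steps 1–5, then 9–17, from 1); the East branch is steps 6–8.

**Three steps most likely to fail**

Step 15 (the proposed new ring closure). The ten-membered closure must outrun simple reduction or dimerisation of the allyl species, the photochemical turnover of chromium is untested on a 3-(bromomethyl)butenolide, and the sense of induction at C7 and C8 under the constraint of the tether is predicted, not shown. The fallback uses known chemistry and a closed-shell allylboron reagent instead of a chromium species. It sets out from aldehyde 26: the allylic bromide is exchanged for boron with B2pin2 and Pd2(dba)3 (cat.) in THF (palladium-catalysed borylation of an allylic halide) to give the allylboronate aldehyde F6. On warming, or with Sc(OTf)3 (cat.), F6 undergoes intramolecular allylboration of the aldehyde through the same closed chair, as known for 2-(alkoxycarbonyl)allylboronates. Aqueous work-up of the borate returns to the route at alcohol 27.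

Step 11 (metathesis to the bromomethyl butenolide). The 2-(bromomethyl)acrylate is an electron-poor 1,1-disubstituted alkene and its allylic bromide can degrade the ruthenium carbene. The fallback keeps the bromide out of the metathesis and installs it afterwards. It sets out from alcohol 18, which is esterified (DCC, DMAP) with 2-{[(4-methoxybenzyl)oxy]methyl}prop-2-enoic acid to give the protected hydroxymethyl acrylate F1. Ring-closing metathesis with the second-generation Grubbs catalyst gives the 3-(4-methoxybenzyloxymethyl)butenolide F2. DDQ removes the benzyl ether to give the 3-(hydroxymethyl)butenolide F3, and CBr4/PPh3 converts the allylic alcohol into the bromide, returning to the route at 22.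

Step 13 (monoacetylation at C9). The orthoester opening may give some primary acetate, and the secondary acetate can migrate to the free primary hydroxyl. The fallback differentiates the diol by protection instead. It sets out from diol 23: TBSOTf and 2,6-lutidine at −78 °C silylate the primary hydroxyl to give the primary silyl ether F4. Acetyl chloride with 2,4,6-collidine acetylates C9–OH to give the silyl ether acetate F5. Brief HF·pyridine at 0 °C removes the primary tert-butyldimethylsilyl group much faster than the TBDPS ethers, returning to the route at 25.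

**Further compounds**

F1 | step 11 | (3S,4E,8Z)-10-[(tert-butyldiphenylsilyl)oxy]-5-{[(tert-butyldiphenylsilyl)oxy]methyl}-9-[(4S)-2,2-dimethyl-1,3-dioxolan-4-yl]deca-1,4,8-trien-3-yl 2-{[(4-methoxybenzyl)oxy]methyl}prop-2-enoate | C=C[C@H](OC(=O)C(=C)COCc1ccc(OC)cc1)/C=C(/CO[Si](c1ccccc1)(c1ccccc1)C(C)(C)C)CC/C=C(/CO[Si](c1ccccc1)(c1ccccc1)C(C)(C)C)[C@H]1COC(C)(C)O1
F2 | step 11 | (5R)-5-[(1E,5Z)-7-[(tert-butyldiphenylsilyl)oxy]-2-{[(tert-butyldiphenylsilyl)oxy]methyl}-6-[(4S)-2,2-dimethyl-1,3-dioxolan-4-yl]hepta-1,5-dien-1-yl]-3-{[(4-methoxybenzyl)oxy]methyl}furan-2(5H)-one | COc1ccc(COCC2=C[C@H](OC2=O)/C=C(/CO[Si](c3ccccc3)(c3ccccc3)C(C)(C)C)CC/C=C(/CO[Si](c3ccccc3)(c3ccccc3)C(C)(C)C)[C@H]3COC(C)(C)O3)cc1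
F3 | step 11 | (5R)-5-[(1E,5Z)-7-[(tert-butyldiphenylsilyl)oxy]-2-{[(tert-butyldiphenylsilyl)oxy]methyl}-6-[(4S)-2,2-dimethyl-1,3-dioxolan-4-yl]hepta-1,5-dien-1-yl]-3-(hydroxymethyl)furan-2(5H)-one | OCC1=C[C@H](OC1=O)/C=C(/CO[Si](c2ccccc2)(c2ccccc2)C(C)(C)C)CC/C=C(/CO[Si](c2ccccc2)(c2ccccc2)C(C)(C)C)[C@H]1COC(C)(C)O1
F4 | step 13 | (5R)-3-(bromomethyl)-5-[(1E,5Z,7S)-8-[(tert-butyldimethylsilyl)oxy]-2,6-bis{[(tert-butyldiphenylsilyl)oxy]methyl}-7-hydroxyocta-1,5-dien-1-yl]furan-2(5H)-one | BrCC1=C[C@H](OC1=O)/C=C(/CO[Si](c2ccccc2)(c2ccccc2)C(C)(C)C)CC/C=C(/CO[Si](c2ccccc2)(c2ccccc2)C(C)(C)C)[C@H](O)CO[Si](C)(C)C(C)(C)C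
F5 | step 13 | (2S,3Z,7E)-8-[(2R)-4-(bromomethyl)-5-oxo-2,5-dihydrofuran-2-yl]-1-[(tert-butyldimethylsilyl)oxy]-3,7-bis{[(tert-butyldiphenylsilyl)oxy]methyl}octa-3,7-dien-2-yl acetate | BrCC1=C[C@H](OC1=O)/C=C(/CO[Si](c2ccccc2)(c2ccccc2)C(C)(C)C)CC/C=C(/CO[Si](c2ccccc2)(c2ccccc2)C(C)(C)C)[C@H](OC(C)=O)CO[Si](C)(C)C(C)(C)C
F6 | step 15 | (2S,3Z,7E)-3,7-bis{[(tert-butyldiphenylsilyl)oxy]methyl}-1-oxo-8-{(2R)-5-oxo-4-[(4,4,5,5-tetramethyl-1,3,2-dioxaborolan-2-yl)methyl]-2,5-dihydrofuran-2-yl}octa-3,7-dien-2-yl acetate | CC1(C)OB(CC2=C[C@H](OC2=O)/C=C(/CO[Si](c3ccccc3)(c3ccccc3)C(C)(C)C)CC/C=C(/CO[Si](c3ccccc3)(c3ccccc3)C(C)(C)C)[C@H](OC(C)=O)C=O)OC1(C)C
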